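(The constants used here belong to no real substance; what happens was integrated by code.)

What I watched first was a leftover: the coupling partner charged beyond the second substrate, which I took as used one for one, so I reckoned with 40.0 mM to hold the target.

common to all: solid substrate 20 mM; coupling partner 60.0 mM; second substrate 20.0 mM; time 3.0 h

| run | temperature | remark |
|---|---|---|
| Sunday's | 40 °C |  |
| Monday's |  | at 60 °C until 1.5 h, from then on at 20 °C |
| Wednesday's | 20 °C |  |
| Saturday's | 60 °C |  |

    starting material + coupling partner ⇌ target (K1 = 380 L mol⁻¹, k1 = 0.108 L mol⁻¹ s⁻¹, Ea1 = 67.0 kJ mol⁻¹, ΔH1 = −88.0 kJ mol⁻¹)
    second substrate + coupling partner → second product (k2 = 0.385 L mol⁻¹ s⁻¹, Ea2 = 42.0 kJ mol⁻¹)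
    starting material + second substrate → cross product (k3 = 0.795 L mol⁻¹ s⁻¹, Ea3 = 64.0 kJ mol⁻¹)
    solid substrate ⇌ starting material, rate k4*(cs4 - [starting material]) while solid is left; crystals form when [starting material] > cs4 (cs4 = 19 mM, k4 = 0.00870 s⁻¹)
    coupling partner → decomposed reagent (k5 = 3.76 × 10⁻⁴ s⁻¹, Ea5 = 106 kJ mol⁻¹)
    (constants at 40 °C)

- given per volume of solution although it is solid: solid substrate
- all constants are for 40 °C and move with temperature by the activation energies and enthalpies
- at the start none of the solid substrate is in solution
- what has only dissolved of solid substrate counts as not reacted

- the flask with the highest amount of target, in percent of the solid substrate charged ("all alike" if they lie within 1.5 percentage points) (Sunday's / Monday's / Wednesday's / Saturday's / all alike)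
- final target, as a percentage of the solid substrate charged, in Sunday's
- final target, as a percentage of the solid substrate charged, in Monday's
- final target, as a percentage of the solid substrate charged, in Wednesday's
- final target, as a percentage of the solid substrate charged, in Saturday's

- I folded the givens into one dimensionless number, the holding number H: the equilibrium constant of step 1 at the flask's temperature, times the leftover after first-order decomposition over the flask's time. Under thermodynamic control, H is c(target) over c(starting material), so the share in target is H over one plus H.
- At 20 °C, K rose to 3810 L mol⁻¹, and the decomposition constant fell to 0.0842 h⁻¹, which made H 118 for Wednesday's.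
- At 60 °C, the decomposition constant was 15.6 h⁻¹, so the partner's lifetime, 3.85 min, was far shorter than the hot 1.5 h of Monday's. Saturday's H was 9.66 × 10⁻²¹.
- Monday's holding number, 9.35 × 10⁻⁹, the cold K times the leftover carried through both halves, stayed tiny although cooling raised K.
- Sunday's H, at 40 °C, was 0.262.
- So I expected <0.001% target in Monday's, <0.001% in Saturday's, and below 99.2% in Wednesday's, where I left the loss to cross product unreckoned. I expected the most target in Wednesday's.
- One number was not enough for Sunday's, whose H of 0.262 gave a first share in target of 20.8%. Partner bound in target does not decompose, so I put that share back as time spent sheltered.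
- That second round gave Sunday's an H of 0.609, and I committed to 37.8%.
- The forecast named Wednesday's, with 41% for Sunday's, 0% for Monday's, 82% for Wednesday's and 0% for Saturday's, and it held that “the later cooling in Monday's cannot recover it”.
- The simulation gave Wednesday's, with 42.6% for Sunday's, 0% for Monday's, 81.8% for Wednesday's and 0% for Saturday's. The forecast stood within its ranges, and my Sunday's figure lay 4.8 percentage points under the reading.
- Monday's H was 9.35 × 10⁻⁹, and the simulation gave 0% target at the end, with 0% of the coupling partner left and 88.2% as starting material. A neighbouring flask was the same Monday's recipe read at 8.0 h. The same reckoning carried the cold decomposition further and took H down to 6.13 × 10⁻⁹. That reading showed 0% target, 0% of the coupling partner left, and 88.2% as starting material.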